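**Retrosynthetic overview**

- Feature: in the target, the butenolide ring oxygen O1, the stereogenic C5, the exocyclic C5–CH2, and the trisubstituted alkene CH=C(CH2OH) whose CH2OH is cis to that CH2 form a six-atom array O–C–C–C=C–C. This is a latent 3,6-dihydro-2H-pyran: ring O = O1, ester-bearing C2 = butenolide C5, C3 = the CH2, C4=C5 = the alkene, acetal C6 = the CH2OH carbon.
- Disconnections, backwards: butenolide C4–CH2OH (Stille coupling on a tetronic triflate); butenolide C3–C4 (Dieckmann closure of an α-acetoxy ester); the dihydropyran (hetero-Diels–Alder reaction of methyl glyoxylate with a (1E)-1-methoxy-2-alkylbuta-1,3-diene); diene C3=C4 (Wittig methylenation of a β-methoxy enal); the E-CH=CH (cross-metathesis); the tertiary carbinol (Sharpless epoxidation and reductive epoxide opening from dihydro-β-ionone).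
- Ring order: the cyclohexene ring is bought in; the temporary dihydropyran is closed in step 12 and opened in steps 13–14; the butenolide is closed in step 17.

Key step: step 12

Assumption: the sense of induction in step 12 is taken to follow that of titanium binaphtholate glyoxylate-ene and hetero-Diels–Alder reactions, where the (R)-ligand gives the (R)-configured α-oxy ester carbon, so the (S)-ligand is specified. Methyl glyoxylate is taken as commercial and is distilled from P2O5 just before use.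

**Route**

Step 1
Reactants: 1 dihydro-β-ionone
Product: 2 ethyl (2E)-3-methyl-5-(2,6,6-trimethylcyclohex-1-en-1-yl)pent-2-enoate
Conditions: (EtO)2P(O)CH2CO2Et, NaH, THF, 0 °C to reflux; minor Z isomer removed by chromatography
Reagents that add atoms: triethyl phosphonoacetate CCOC(=O)CP(=O)(OCC)OCC
Why: Horner–Wadsworth–Emmons olefination of a methyl ketone should favour the E ester (ester trans to the longer chain) and leave a separable minor Z isomer.

Step 2
Reactants: 2 ethyl (2E)-3-methyl-5-(2,6,6-trimethylcyclohex-1-en-1-yl)pent-2-enoate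
Product: 3 (2E)-3-methyl-5-(2,6,6-trimethylcyclohex-1-en-1-yl)pent-2-en-1-ol
Conditions: iBu2AlH (2.2 equiv), CH2Cl2, −78 °C
Reagents that add atoms: none
Why: 1,2-reduction of an enoate by iBu2AlH should give the allylic alcohol without touching either alkene.

Step 3
Reactants: 3 (2E)-3-methyl-5-(2,6,6-trimethylcyclohex-1-en-1-yl)pent-2-en-1-ol
Product: 4 [(2S,3S)-3-methyl-3-[2-(2,6,6-trimethylcyclohex-1-en-1-yl)ethyl]oxiran-2-yl]methanol
Conditions: Ti(OiPr)4 (10 mol%), L-(+)-diethyl tartrate (12 mol%), t-BuOOH, 4 Å MS, CH2Cl2, −20 °C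
Reagents that add atoms: tert-butyl hydroperoxide CC(C)(C)OO
Why: Sharpless asymmetric epoxidation, in which the L-(+)-tartrate ligand should deliver oxygen to the face that gives the (2S,3S)-epoxide, as for other E-3,3-disubstituted allylic alcohols of the geraniol type, while the tetrasubstituted ring alkene has no directing hydroxyl and should stay.

Step 4
Reactants: 4 [(2S,3S)-3-methyl-3-[2-(2,6,6-trimethylcyclohex-1-en-1-yl)ethyl]oxiran-2-yl]methanol
Product: 5 (2S,3R)-3-(iodomethyl)-2-methyl-2-[2-(2,6,6-trimethylcyclohex-1-en-1-yl)ethyl]oxirane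
Conditions: PPh3, imidazole, I2, Et2O/MeCN, 0 °C
Reagents that add atoms: iodine II
Why: Appel-type iodination of the primary alcohol proceeds by SN2 displacement at CH2, so neither epoxide stereocentre is touched (the descriptor at the CH carbon changes only because of the priority of CH2I).

Step 5
Reactants: 5 (2S,3R)-3-(iodomethyl)-2-methyl-2-[2-(2,6,6-trimethylcyclohex-1-en-1-yl)ethyl]oxirane
Product: 6 (3S)-3-methyl-5-(2,6,6-trimethylcyclohex-1-en-1-yl)pent-1-en-3-ol
Conditions: Zn dust, EtOH, reflux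
Reagents that add atoms: none
Why: zinc-mediated reductive elimination of a β-iodo epoxide (insertion into C–I, then β-elimination that breaks the CH–O bond) should give the transposed allylic alcohol, and the C–O bond at the quaternary carbon is never broken, so the (S) tertiary carbinol is carried over from the epoxide.

Step 6
Reactants: 7 methyl pent-4-enoate
Product: 9 methyl (2E)-2-(methoxymethylidene)pent-4-enoate, via sodium formyl ester enolate 8 (not isolated)
Conditions: NaH, HCO2Me, THF/DMF, 0 °C to rt; then Me2SO4, rt; minor Z isomer removed by chromatography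
Reagents that add atoms: methyl formate COC=O; dimethyl sulfate COS(=O)(=O)OC
Why: crossed Claisen formylation followed by O-methylation of the formyl ester enolate in a dipolar solvent is the standard β-methoxyacrylate synthesis and should favour the E isomer (OMe anti to the ester).

Step 7
Reactants: 6 (3S)-3-methyl-5-(2,6,6-trimethylcyclohex-1-en-1-yl)pent-1-en-3-ol; 9 methyl (2E)-2-(methoxymethylidene)pent-4-enoate (3 equiv)
Product: 10 methyl (2E,4E,6S)-6-hydroxy-2-(methoxymethylidene)-6-methyl-8-(2,6,6-trimethylcyclohex-1-en-1-yl)oct-4-enoate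
Conditions: second-generation Hoveyda–Grubbs catalyst RuCl2(H2IMes)(=CH-C6H4-2-OiPr) (5 mol%), CH2Cl2, 40 °C
Reagents that add atoms: none
Why: olefin cross-metathesis between a free tertiary allylic alcohol (slow to homodimerise) and an excess of a terminal allyl partner should give the E-disubstituted alkene under thermodynamic control, the trisubstituted push–pull enol ether and the tetrasubstituted ring alkene being inert to the ruthenium carbene.

Step 8
Reactants: 10 methyl (2E,4E,6S)-6-hydroxy-2-(methoxymethylidene)-6-methyl-8-(2,6,6-trimethylcyclohex-1-en-1-yl)oct-4-enoate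
Product: 11 methyl (2E,4E,6S)-2-(methoxymethylidene)-6-methyl-6-(triethylsilyloxy)-8-(2,6,6-trimethylcyclohex-1-en-1-yl)oct-4-enoate
Conditions: Et3SiOTf, 2,6-lutidine, CH2Cl2, −78 to 0 °C
Reagents that add atoms: triethylsilyl trifluoromethanesulfonate CC[Si](CC)(CC)OS(=O)(=O)C(F)(F)F
Why: silylation of a hindered tertiary alcohol needs the silyl triflate, and the buffered conditions should leave the deactivated enol ether alone.

Step 9
Reactants: 11 methyl (2E,4E,6S)-2-(methoxymethylidene)-6-methyl-6-(triethylsilyloxy)-8-(2,6,6-trimethylcyclohex-1-en-1-yl)oct-4-enoate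
Product: 12 (2E,4E,6S)-2-(methoxymethylidene)-6-methyl-6-(triethylsilyloxy)-8-(2,6,6-trimethylcyclohex-1-en-1-yl)oct-4-en-1-ol
Conditions: iBu2AlH (2.5 equiv), CH2Cl2, −78 °C; aqueous potassium sodium tartrate work-up
Reagents that add atoms: none
Why: 1,2-reduction of the β-methoxyacrylate ester by iBu2AlH should give the 3-methoxyallyl alcohol with the enol ether geometry intact, provided the work-up stays non-acidic.

Step 10
Reactants: 12 (2E,4E,6S)-2-(methoxymethylidene)-6-methyl-6-(triethylsilyloxy)-8-(2,6,6-trimethylcyclohex-1-en-1-yl)oct-4-en-1-ol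
Product: 13 (2E,4E,6S)-2-(methoxymethylidene)-6-methyl-6-(triethylsilyloxy)-8-(2,6,6-trimethylcyclohex-1-en-1-yl)oct-4-enal
Conditions: MnO2 (activated, excess), CH2Cl2, rt
Reagents that add atoms: none
Why: neutral MnO2 oxidation of an allylic alcohol should give the β-methoxy enal, whose E form (OMe anti to CHO) is also the thermodynamically preferred one.

Step 11
Reactants: 13 (2E,4E,6S)-2-(methoxymethylidene)-6-methyl-6-(triethylsilyloxy)-8-(2,6,6-trimethylcyclohex-1-en-1-yl)oct-4-enal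
Product: 14 (1E)-1-methoxy-2-[(2E,4S)-4-methyl-4-(triethylsilyloxy)-6-(2,6,6-trimethylcyclohex-1-en-1-yl)hex-2-en-1-yl]buta-1,3-diene
Conditions: Ph3PCH3Br, KN(SiMe3)2, THF, 0 °C; then 13, −78 °C to rt; base-washed silica, used at once
Reagents that add atoms: methyltriphenylphosphonium bromide C[P+](c1ccccc1)(c1ccccc1)c1ccccc1.[Br-]
Why: Wittig methylenation of a 3-alkoxyacrolein converts CHO into the vinyl group without touching the enol ether, so OMe stays trans to the new vinyl group and the diene is obtained as the 1E isomer.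

Step 12
Reactants: 14 (1E)-1-methoxy-2-[(2E,4S)-4-methyl-4-(triethylsilyloxy)-6-(2,6,6-trimethylcyclohex-1-en-1-yl)hex-2-en-1-yl]buta-1,3-diene; 15 methyl glyoxylate
Product: 16 methyl (2S,6R)-6-methoxy-5-[(2E,4S)-4-methyl-4-(triethylsilyloxy)-6-(2,6,6-trimethylcyclohex-1-en-1-yl)hex-2-en-1-yl]-3,6-dihydro-2H-pyran-2-carboxylate (cis)
Conditions: TiCl2[(S)-1,1'-bi-2-naphtholate] (10 mol%; from TiCl2(OiPr)2 and (S)-1,1'-bi-2-naphthol, 4 Å MS), CH2Cl2, −30 °C
Reagents that add atoms: none
Why: The titanium centre binds methyl glyoxylate through the aldehyde and ester oxygens, and the s-cis (1E)-methoxydiene adds in a concerted, asynchronous endo [4+2], its terminal CH2 (C4) bonding to the aldehyde carbon and the carbonyl oxygen to the methoxy-bearing C1. The closest known reaction is the catalytic asymmetric hetero-Diels–Alder reaction of glyoxylate esters with 1-methoxybuta-1,3-dienes under tetravalent titanium binaphtholate catalysis, applied here to a diene with an allyl-type C2 substituent. The six-membered 3,6-dihydro-2H-pyran closes by intermolecular cycloaddition, both ring bonds (C–C and acetal C–O) forming in the same step and the new ring alkene being cis by necessity. The ester-bearing C2 (S) is set by the catalyst, whose (S)-ligand is chosen to expose the aldehyde face leading to this configuration, and the acetal C6 (R, cis to the ester) by the endo orientation of the ester together with the 1E diene geometry; C6 is erased in step 13, so only the aldehyde face matters for the target. The step needs regiocontrol, secured by the donor methoxy group that makes C4 the nucleophilic terminus, and chemoselectivity, secured because the tetrasubstituted ring alkene and the E-disubstituted alkene are far weaker partners for the activated aldehyde than the electron-rich diene and because the tertiary hydroxyl is masked as its triethylsilyl ether.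

Step 13
Reactants: 16 methyl (2S,6R)-6-methoxy-5-[(2E,4S)-4-methyl-4-(triethylsilyloxy)-6-(2,6,6-trimethylcyclohex-1-en-1-yl)hex-2-en-1-yl]-3,6-dihydro-2H-pyran-2-carboxylate
Product: 17 methyl (2S)-6-hydroxy-5-[(2E,4S)-4-methyl-4-(triethylsilyloxy)-6-(2,6,6-trimethylcyclohex-1-en-1-yl)hex-2-en-1-yl]-3,6-dihydro-2H-pyran-2-carboxylate (anomer mixture)
Conditions: PPTS (cat.), acetone/H2O, 0 °C to rt
Reagents that add atoms: water O
Why: the allylic mixed acetal should hydrolyse through its stabilised oxocarbenium ion under acid mild enough to spare the tertiary triethylsilyl ether, and the ring keeps the alkene cis.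

Step 14
Reactants: 17 methyl (2S)-6-hydroxy-5-[(2E,4S)-4-methyl-4-(triethylsilyloxy)-6-(2,6,6-trimethylcyclohex-1-en-1-yl)hex-2-en-1-yl]-3,6-dihydro-2H-pyran-2-carboxylate
Product: 19 methyl (2S,4Z,7E,9S)-2-hydroxy-5-(hydroxymethyl)-9-methyl-9-(triethylsilyloxy)-11-(2,6,6-trimethylcyclohex-1-en-1-yl)undeca-4,7-dienoate, via open-chain Z-hydroxy enal 18 (not isolated)
Conditions: NaBH4, CeCl3·7H2O, MeOH, −40 °C
Reagents that add atoms: none
Why: Luche reduction should trap the ring-opened Z-enal by 1,2-hydride addition as soon as it forms from the lactol, faster than it can isomerise and faster than the α-hydroxy ester is reduced at this temperature, so the CH2OH ends up cis to the CH2 leading to the carbinol.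

Step 15
Reactants: 19 methyl (2S,4Z,7E,9S)-2-hydroxy-5-(hydroxymethyl)-9-methyl-9-(triethylsilyloxy)-11-(2,6,6-trimethylcyclohex-1-en-1-yl)undeca-4,7-dienoate
Product: 20 methyl (2S,4Z,7E,9S)-5-[(tert-butyldimethylsilyloxy)methyl]-2-hydroxy-9-methyl-9-(triethylsilyloxy)-11-(2,6,6-trimethylcyclohex-1-en-1-yl)undeca-4,7-dienoate
Conditions: TBSCl (1.05 equiv), imidazole, CH2Cl2, 0 °C
Reagents that add atoms: tert-butyldimethylsilyl chloride CC(C)(C)[Si](C)(C)Cl
Why: silylation should select the primary allylic hydroxyl over the more hindered and less nucleophilic secondary hydroxyl next to the ester.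

Step 16
Reactants: 20 methyl (2S,4Z,7E,9S)-5-[(tert-butyldimethylsilyloxy)methyl]-2-hydroxy-9-methyl-9-(triethylsilyloxy)-11-(2,6,6-trimethylcyclohex-1-en-1-yl)undeca-4,7-dienoate
Product: 21 methyl (2S,4Z,7E,9S)-2-acetoxy-5-[(tert-butyldimethylsilyloxy)methyl]-9-methyl-9-(triethylsilyloxy)-11-(2,6,6-trimethylcyclohex-1-en-1-yl)undeca-4,7-dienoate
Conditions: Ac2O, pyridine, DMAP (cat.), CH2Cl2, 0 °C to rt
Reagents that add atoms: acetic anhydride CC(=O)OC(C)=O
Why: DMAP-catalysed acylation of the secondary alcohol occurs at oxygen and leaves the carbinol configuration untouched.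

Step 17
Reactants: 21 methyl (2S,4Z,7E,9S)-2-acetoxy-5-[(tert-butyldimethylsilyloxy)methyl]-9-methyl-9-(triethylsilyloxy)-11-(2,6,6-trimethylcyclohex-1-en-1-yl)undeca-4,7-dienoate
Product: 22 (5S)-5-[(2Z,5E,7S)-3-[(tert-butyldimethylsilyloxy)methyl]-7-methyl-7-(triethylsilyloxy)-9-(2,6,6-trimethylcyclohex-1-en-1-yl)nona-2,5-dien-1-yl]-4-hydroxyfuran-2(5H)-one
Conditions: LiN(SiMe3)2 (2.5 equiv), THF, −78 to −20 °C; then cold dilute HCl to pH 3
Reagents that add atoms: none
Why: Dieckmann condensation of an α-acetoxy ester, in which the acetate enolate formed kinetically at the methyl group closes the five-membered ring by 5-exo-trig attack on the methyl ester, is the standard tetronic acid synthesis and at low temperature should not epimerise the carbinol carbon that becomes C5.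

Step 18
Reactants: 22 (5S)-5-[(2Z,5E,7S)-3-[(tert-butyldimethylsilyloxy)methyl]-7-methyl-7-(triethylsilyloxy)-9-(2,6,6-trimethylcyclohex-1-en-1-yl)nona-2,5-dien-1-yl]-4-hydroxyfuran-2(5H)-one
Product: 23 (2S)-2-[(2Z,5E,7S)-3-[(tert-butyldimethylsilyloxy)methyl]-7-methyl-7-(triethylsilyloxy)-9-(2,6,6-trimethylcyclohex-1-en-1-yl)nona-2,5-dien-1-yl]-5-oxo-2,5-dihydrofuran-3-yl trifluoromethanesulfonate
Conditions: Tf2O, iPr2NEt, CH2Cl2, −78 °C
Reagents that add atoms: trifluoromethanesulfonic anhydride O=S(=O)(OS(=O)(=O)C(F)(F)F)C(F)(F)F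
Why: O-sulfonylation of the vinylogous acid with a hindered base at low temperature should give the vinyl triflate without deprotonating C5.

Step 19
Reactants: 23 (2S)-2-[(2Z,5E,7S)-3-[(tert-butyldimethylsilyloxy)methyl]-7-methyl-7-(triethylsilyloxy)-9-(2,6,6-trimethylcyclohex-1-en-1-yl)nona-2,5-dien-1-yl]-5-oxo-2,5-dihydrofuran-3-yl trifluoromethanesulfonate
Product: 24 (5S)-5-[(2Z,5E,7S)-3-[(tert-butyldimethylsilyloxy)methyl]-7-methyl-7-(triethylsilyloxy)-9-(2,6,6-trimethylcyclohex-1-en-1-yl)nona-2,5-dien-1-yl]-4-(hydroxymethyl)furan-2(5H)-one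
Conditions: Bu3SnCH2OH, Pd(PPh3)4 (5 mol%), LiCl, 1,4-dioxane, 80 °C
Reagents that add atoms: (tributylstannyl)methanol CCCC[Sn](CCCC)(CCCC)CO
Why: Stille coupling, in which zerovalent palladium inserts into the activated C–OTf bond of the β-triflyloxy enoate and the α-oxygenated CH2OH group is transferred from tin in preference to butyl, under base-free conditions that should not epimerise C5.

Step 20
Reactants: 24 (5S)-5-[(2Z,5E,7S)-3-[(tert-butyldimethylsilyloxy)methyl]-7-methyl-7-(triethylsilyloxy)-9-(2,6,6-trimethylcyclohex-1-en-1-yl)nona-2,5-dien-1-yl]-4-(hydroxymethyl)furan-2(5H)-one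
Product: 25 (5S)-5-[(2Z,5E,7S)-7-hydroxy-3-(hydroxymethyl)-7-methyl-9-(2,6,6-trimethylcyclohex-1-en-1-yl)nona-2,5-dien-1-yl]-4-(hydroxymethyl)furan-2(5H)-one (target)
Conditions: HF·pyridine, pyridine, THF, 0 °C to rt
Reagents that add atoms: none
Why: pyridine-buffered fluoride desilylation should remove both silyl ethers under conditions too weakly acidic to ionise the tertiary allylic alcohol and too weakly basic to deprotonate the butenolide at C5.

**Compound list**

1 | dihydro-β-ionone | CC(=O)CCC1=C(C)CCCC1(C)C | starting material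
2 | ethyl (2E)-3-methyl-5-(2,6,6-trimethylcyclohex-1-en-1-yl)pent-2-enoate | CCOC(=O)/C=C(\C)CCC1=C(C)CCCC1(C)C | intermediate
3 | (2E)-3-methyl-5-(2,6,6-trimethylcyclohex-1-en-1-yl)pent-2-en-1-ol | OC/C=C(\C)CCC1=C(C)CCCC1(C)C | intermediate
4 | [(2S,3S)-3-methyl-3-[2-(2,6,6-trimethylcyclohex-1-en-1-yl)ethyl]oxiran-2-yl]methanol | OC[C@@H]1O[C@@]1(C)CCC2=C(C)CCCC2(C)C | intermediate
5 | (2S,3R)-3-(iodomethyl)-2-methyl-2-[2-(2,6,6-trimethylcyclohex-1-en-1-yl)ethyl]oxirane | IC[C@@H]1O[C@@]1(C)CCC2=C(C)CCCC2(C)C | intermediate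
6 | (3S)-3-methyl-5-(2,6,6-trimethylcyclohex-1-en-1-yl)pent-1-en-3-ol | C=C[C@@](C)(O)CCC1=C(C)CCCC1(C)C | intermediate
7 | methyl pent-4-enoate | C=CCCC(=O)OC | starting material
8 | sodium enolate of methyl 2-formylpent-4-enoate | C=CCC(=C[O-])C(=O)OC.[Na+] | intermediate (not isolated)
9 | methyl (2E)-2-(methoxymethylidene)pent-4-enoate | CO/C=C(\CC=C)C(=O)OC | intermediate
10 | methyl (2E,4E,6S)-6-hydroxy-2-(methoxymethylidene)-6-methyl-8-(2,6,6-trimethylcyclohex-1-en-1-yl)oct-4-enoate | CC1=C(CC[C@](C)(O)/C=C/C/C(=C\OC)C(=O)OC)C(C)(C)CCC1 | intermediate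
11 | methyl (2E,4E,6S)-2-(methoxymethylidene)-6-methyl-6-(triethylsilyloxy)-8-(2,6,6-trimethylcyclohex-1-en-1-yl)oct-4-enoate | CC1=C(CC[C@](C)(O[Si](CC)(CC)CC)/C=C/C/C(=C\OC)C(=O)OC)C(C)(C)CCC1 | intermediate
12 | (2E,4E,6S)-2-(methoxymethylidene)-6-methyl-6-(triethylsilyloxy)-8-(2,6,6-trimethylcyclohex-1-en-1-yl)oct-4-en-1-ol | CC1=C(CC[C@](C)(O[Si](CC)(CC)CC)/C=C/C/C(=C\OC)CO)C(C)(C)CCC1 | intermediate
13 | (2E,4E,6S)-2-(methoxymethylidene)-6-methyl-6-(triethylsilyloxy)-8-(2,6,6-trimethylcyclohex-1-en-1-yl)oct-4-enal | CC1=C(CC[C@](C)(O[Si](CC)(CC)CC)/C=C/C/C(=C\OC)C=O)C(C)(C)CCC1 | intermediate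
14 | (1E)-1-methoxy-2-[(2E,4S)-4-methyl-4-(triethylsilyloxy)-6-(2,6,6-trimethylcyclohex-1-en-1-yl)hex-2-en-1-yl]buta-1,3-diene | CC1=C(CC[C@](C)(O[Si](CC)(CC)CC)/C=C/C/C(C=C)=C\OC)C(C)(C)CCC1 | intermediate
15 | methyl glyoxylate | COC(=O)C=O | starting material
16 | methyl (2S,6R)-6-methoxy-5-[(2E,4S)-4-methyl-4-(triethylsilyloxy)-6-(2,6,6-trimethylcyclohex-1-en-1-yl)hex-2-en-1-yl]-3,6-dihydro-2H-pyran-2-carboxylate | CC1=C(CC[C@](C)(O[Si](CC)(CC)CC)/C=C/CC2=CC[C@@H](C(=O)OC)O[C@H]2OC)C(C)(C)CCC1 | intermediate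
17 | methyl (2S)-6-hydroxy-5-[(2E,4S)-4-methyl-4-(triethylsilyloxy)-6-(2,6,6-trimethylcyclohex-1-en-1-yl)hex-2-en-1-yl]-3,6-dihydro-2H-pyran-2-carboxylate | CC1=C(CC[C@](C)(O[Si](CC)(CC)CC)/C=C/CC2=CC[C@@H](C(=O)OC)OC2O)C(C)(C)CCC1 | intermediate
18 | methyl (2S,4Z,7E,9S)-5-formyl-2-hydroxy-9-methyl-9-(triethylsilyloxy)-11-(2,6,6-trimethylcyclohex-1-en-1-yl)undeca-4,7-dienoate | CC1=C(CC[C@](C)(O[Si](CC)(CC)CC)/C=C/C/C(=C/C[C@H](O)C(=O)OC)C=O)C(C)(C)CCC1 | intermediate (not isolated)
19 | methyl (2S,4Z,7E,9S)-2-hydroxy-5-(hydroxymethyl)-9-methyl-9-(triethylsilyloxy)-11-(2,6,6-trimethylcyclohex-1-en-1-yl)undeca-4,7-dienoate | CC1=C(CC[C@](C)(O[Si](CC)(CC)CC)/C=C/C/C(=C/C[C@H](O)C(=O)OC)CO)C(C)(C)CCC1 | intermediate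
20 | methyl (2S,4Z,7E,9S)-5-[(tert-butyldimethylsilyloxy)methyl]-2-hydroxy-9-methyl-9-(triethylsilyloxy)-11-(2,6,6-trimethylcyclohex-1-en-1-yl)undeca-4,7-dienoate | CC1=C(CC[C@](C)(O[Si](CC)(CC)CC)/C=C/C/C(=C/C[C@H](O)C(=O)OC)CO[Si](C)(C)C(C)(C)C)C(C)(C)CCC1 | intermediate
21 | methyl (2S,4Z,7E,9S)-2-acetoxy-5-[(tert-butyldimethylsilyloxy)methyl]-9-methyl-9-(triethylsilyloxy)-11-(2,6,6-trimethylcyclohex-1-en-1-yl)undeca-4,7-dienoate | CC1=C(CC[C@](C)(O[Si](CC)(CC)CC)/C=C/C/C(=C/C[C@H](OC(C)=O)C(=O)OC)CO[Si](C)(C)C(C)(C)C)C(C)(C)CCC1 | intermediate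
22 | (5S)-5-[(2Z,5E,7S)-3-[(tert-butyldimethylsilyloxy)methyl]-7-methyl-7-(triethylsilyloxy)-9-(2,6,6-trimethylcyclohex-1-en-1-yl)nona-2,5-dien-1-yl]-4-hydroxyfuran-2(5H)-one | CC1=C(CC[C@](C)(O[Si](CC)(CC)CC)/C=C/C/C(=C/C[C@@H]2OC(=O)C=C2O)CO[Si](C)(C)C(C)(C)C)C(C)(C)CCC1 | intermediate
23 | (2S)-2-[(2Z,5E,7S)-3-[(tert-butyldimethylsilyloxy)methyl]-7-methyl-7-(triethylsilyloxy)-9-(2,6,6-trimethylcyclohex-1-en-1-yl)nona-2,5-dien-1-yl]-5-oxo-2,5-dihydrofuran-3-yl trifluoromethanesulfonate | CC1=C(CC[C@](C)(O[Si](CC)(CC)CC)/C=C/C/C(=C/C[C@@H]2OC(=O)C=C2OS(=O)(=O)C(F)(F)F)CO[Si](C)(C)C(C)(C)C)C(C)(C)CCC1 | intermediate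
24 | (5S)-5-[(2Z,5E,7S)-3-[(tert-butyldimethylsilyloxy)methyl]-7-methyl-7-(triethylsilyloxy)-9-(2,6,6-trimethylcyclohex-1-en-1-yl)nona-2,5-dien-1-yl]-4-(hydroxymethyl)furan-2(5H)-one | CC1=C(CC[C@](C)(O[Si](CC)(CC)CC)/C=C/C/C(=C/C[C@@H]2OC(=O)C=C2CO)CO[Si](C)(C)C(C)(C)C)C(C)(C)CCC1 | intermediate
25 | (5S)-5-[(2Z,5E,7S)-7-hydroxy-3-(hydroxymethyl)-7-methyl-9-(2,6,6-trimethylcyclohex-1-en-1-yl)nona-2,5-dien-1-yl]-4-(hydroxymethyl)furan-2(5H)-one | CC1=C(CC[C@](C)(O)/C=C/C/C(=C/C[C@@H]2OC(=O)C=C2CO)CO)C(C)(C)CCC1 | target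

**Step count**

Total steps: 20. Longest linear sequence: 19 steps (steps 1–5, then 7–20); step 6 is a one-step branch.

**Steps most likely to fail, with fallbacks**

1. Step 12. The catalyst may discriminate poorly between the aldehyde faces with this 2-substituted diene, or the activated aldehyde may be diverted into stepwise aldol-type addition while the Lewis acid degrades the acid-sensitive methoxydiene. Fallback with auxiliary control in place of catalyst control, setting out from 14 and returning at 16: commercial N-acryloyl-(2R)-bornane-10,2-sultam is ozonised (O3, CH2Cl2, −78 °C; Me2S) to N-glyoxyloyl-(2R)-bornane-10,2-sultam F1. This dienophile is combined with 14 under Eu(fod)3 (2 mol%) in CH2Cl2 at 0 °C, a mild lanthanide-catalysed hetero-Diels–Alder reaction in which the sultam, not a chiral catalyst, fixes the aldehyde face. By the sense of the allylation and ene reactions of this glyoxylamide, the (2R)-sultam is expected to give the (S) α-oxy centre and hence the acyl sultam cycloadduct F2. Methanolysis with Mg(OMe)2 in MeOH at 0 °C should release the auxiliary and give 16.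

2. Step 19. Transfer of the hydroxymethyl group from tin may be slow, so that hydrolysis or reduction of the triflate, or epimerisation at C5 through the 2-oxyfuran tautomer on prolonged heating, overtakes the coupling. Fallback that builds the hydroxymethyl-bearing carbon before the lactone is closed, setting out from 20 and returning at 24: 20 is converted with Me(MeO)NH·HCl and iPrMgCl (THF, −20 °C) into the N-methoxy-N-methylamide F3. (4-Methoxybenzyloxy)methyllithium, from Bu3SnCH2OCH2C6H4OMe and n-BuLi at −78 °C, is added to give the α-hydroxy ketone F4. Ketenylidenetriphenylphosphorane (Ph3P=C=C=O, toluene, 60 °C) acylates the hydroxyl and closes the ring by intramolecular Wittig reaction under neutral conditions to the 4-(4-methoxybenzyloxymethyl)butenolide F5. DDQ in CH2Cl2/pH 7 buffer then removes the benzyl-type ether to give 24.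

3. Step 7. The hindered tertiary allylic alcohol may turn over poorly, so that homodimerisation of 9, double-bond migration or catalyst decay takes over. Fallback without metathesis, setting out from 4 and returning at 11: 4 is oxidised (SO3·pyridine, DMSO, iPr2NEt, CH2Cl2, 0 °C) to the epoxy aldehyde F6 and methylenated (Ph3PCH3Br, KN(SiMe3)2, THF) to the vinyl epoxide F7. Pd(PPh3)4 (3 mol%) with dimethyl malonate in THF opens the vinyl epoxide by π-allyl formation and 1,4-attack of the soft nucleophile at the distal terminus, giving the E-alkene and the free tertiary alcohol of unchanged configuration in the malonate F8. Silylation (Et3SiOTf, 2,6-lutidine) gives the triethylsilyl ether F9, and Krapcho demethoxycarbonylation (LiCl, DMSO/H2O, 140 °C) gives the monoester F10. Formylation and O-methylation as in step 6 (NaH, HCO2Me; then Me2SO4) then give 11.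

**Further compounds**

F1 | step 12 | N-glyoxyloyl-(2R)-bornane-10,2-sultam | O=CC(=O)N1[C@@H]2C[C@H]3CC[C@]2(CS1(=O)=O)C3(C)C
F2 | step 12 | (2R)-N-{[(2S,6R)-6-methoxy-5-[(2E,4S)-4-methyl-4-(triethylsilyloxy)-6-(2,6,6-trimethylcyclohex-1-en-1-yl)hex-2-en-1-yl]-3,6-dihydro-2H-pyran-2-yl]carbonyl}bornane-10,2-sultam | CC1=C(CC[C@](C)(O[Si](CC)(CC)CC)/C=C/CC2=CC[C@@H](C(=O)N3[C@@H]4C[C@H]5CC[C@]4(CS3(=O)=O)C5(C)C)O[C@H]2OC)C(C)(C)CCC1
F3 | step 19 | (2S,4Z,7E,9S)-5-[(tert-butyldimethylsilyloxy)methyl]-2-hydroxy-N-methoxy-N,9-dimethyl-9-(triethylsilyloxy)-11-(2,6,6-trimethylcyclohex-1-en-1-yl)undeca-4,7-dienamide | CC1=C(CC[C@](C)(O[Si](CC)(CC)CC)/C=C/C/C(=C/C[C@H](O)C(=O)N(C)OC)CO[Si](C)(C)C(C)(C)C)C(C)(C)CCC1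
F4 | step 19 | (3S,5Z,8E,10S)-6-[(tert-butyldimethylsilyloxy)methyl]-3-hydroxy-1-(4-methoxybenzyloxy)-10-methyl-10-(triethylsilyloxy)-12-(2,6,6-trimethylcyclohex-1-en-1-yl)dodeca-5,8-dien-2-one | CC1=C(CC[C@](C)(O[Si](CC)(CC)CC)/C=C/C/C(=C/C[C@H](O)C(=O)COCc2ccc(OC)cc2)CO[Si](C)(C)C(C)(C)C)C(C)(C)CCC1
F5 | step 19 | (5S)-5-[(2Z,5E,7S)-3-[(tert-butyldimethylsilyloxy)methyl]-7-methyl-7-(triethylsilyloxy)-9-(2,6,6-trimethylcyclohex-1-en-1-yl)nona-2,5-dien-1-yl]-4-[(4-methoxybenzyloxy)methyl]furan-2(5H)-one | CC1=C(CC[C@](C)(O[Si](CC)(CC)CC)/C=C/C/C(=C/C[C@@H]2OC(=O)C=C2COCc3ccc(OC)cc3)CO[Si](C)(C)C(C)(C)C)C(C)(C)CCC1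
F6 | step 7 | (2R,3S)-3-methyl-3-[2-(2,6,6-trimethylcyclohex-1-en-1-yl)ethyl]oxirane-2-carbaldehyde | O=C[C@@H]1O[C@@]1(C)CCC2=C(C)CCCC2(C)C
F7 | step 7 | (2S,3S)-3-ethenyl-2-methyl-2-[2-(2,6,6-trimethylcyclohex-1-en-1-yl)ethyl]oxirane | C=C[C@@H]1O[C@@]1(C)CCC2=C(C)CCCC2(C)C
F8 | step 7 | dimethyl 2-[(2E,4S)-4-hydroxy-4-methyl-6-(2,6,6-trimethylcyclohex-1-en-1-yl)hex-2-en-1-yl]propanedioate | CC1=C(CC[C@](C)(O)/C=C/CC(C(=O)OC)C(=O)OC)C(C)(C)CCC1
F9 | step 7 | dimethyl 2-[(2E,4S)-4-methyl-4-(triethylsilyloxy)-6-(2,6,6-trimethylcyclohex-1-en-1-yl)hex-2-en-1-yl]propanedioate | CC1=C(CC[C@](C)(O[Si](CC)(CC)CC)/C=C/CC(C(=O)OC)C(=O)OC)C(C)(C)CCC1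
F10 | step 7 | methyl (4E,6S)-6-methyl-6-(triethylsilyloxy)-8-(2,6,6-trimethylcyclohex-1-en-1-yl)oct-4-enoate | CC1=C(CC[C@](C)(O[Si](CC)(CC)CC)/C=C/CCC(=O)OC)C(C)(C)CCC1
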